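**Strategy.** Everything rests on closing the bridging cyclopentane ring D (C-8, C-14, C-13, C-16, C-15) last, through the C-13–C-16 bond. The key step exploits the 1,3-diaxial relationship of C-8 and C-13 across ring C. One C-12=C-13 alkene, made early by a Diels–Alder reaction, supplies both neighbours of that bond. Iodolactonisation with the C-20 acid installs the 12α-lactone oxygen and a 13-iodide, and locks ring C in the chair that holds the 8β-propargyl arm axial over C-13. A tin-mediated 5-exo-dig radical cyclisation of this iodide onto the alkyne then forges ring D, fixes C-13 and delivers the C-16=C-17 methylene in one operation. The precursor is a tetracyclic iodo lactone bearing the complete ring A diol.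

Key step: step 17

Locants: gibberellane numbering of the target is used for all intermediates; β is the face of 5-H, 9-H and the C-15–C-16 bridge, α the face of C-19, C-20 and the 12-oxygen.

Assumption: one hand of the oxazaborolidinium catalyst is taken to give the (3aR,7aR) enantiomer of 3 by the usual model for 2-cycloalkenones (ketone bound to boron, diene adding to the face remote from the aryl shield); which hand does so is to be established on the first run.

**Step 1**
Reactants: 1 methyl 3-oxocyclopent-1-ene-1-carboxylate; 2 buta-1,3-diene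
Product: 3 methyl (3aR,7aR)-3-oxo-2,3,3a,4,7,7a-hexahydro-1H-indene-7a-carboxylate (rings B and C cis-fused; ester on C-8, ketone at C-10, C-12=C-13)
Conditions: B-(o-tolyl) oxazaborolidine of α,α-diphenylprolinol (20 mol %, the antipode that gives (3aR,7aR)-3), Tf2NH (18 mol %), 2 (5 equiv), CH2Cl2, −78 → −40 °C
Reagents that add atoms: none
Why: Diels–Alder reaction: the ketone-bound cationic oxazaborolidine activates the doubly activated C-8=C-9 alkene and shields one face, so suprafacial addition should set the cis B/C fusion (quaternary C-8 and C-9) in one absolute sense and place the ring C alkene at C-12=C-13.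

**Step 2**
Reactants: 3 cis-fused keto ester
Product: 4 the C-5=C-6 enone of 3 (methyl cis-3-oxo-3,3a,4,7-tetrahydro-7aH-indene-7a-carboxylate; ring-fusion configuration of 3)
Conditions: IBX (2.5 equiv), DMSO/fluorobenzene, 70 °C
Reagents that add atoms: none
Why: IBX-mediated α,β-dehydrogenation of the ketone can only run towards C-5/C-6 because C-8 bears no hydrogen, and the ring-fusion centres are untouched.

**Step 3**
Reactants: 4 bicyclic enone
Product: 6 enol triflate (10-OTf on C-5=C-10; 6β-C(SMe)3; 8β-CO2Me; 9β-H), via lithium enolate 5 (not isolated)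
Conditions: HC(SMe)3, n-BuLi, THF, −78 °C; then 4, −78 °C; then PhNTf2, −78 → 0 °C
Reagents that add atoms: tris(methylthio)methane CSC(SC)SC; N-phenylbis(trifluoromethanesulfonimide) O=S(=O)(N(c1ccccc1)S(=O)(=O)C(F)(F)F)C(F)(F)F
Why: Michael addition of the soft carboxyl-anion equivalent LiC(SMe)3 should occur at C-6 from the convex β face of the cis-fused bicycle (anti to ring C), and O-triflation of the regiodefined enolate fixes the C-5=C-10 double bond.

**Step 4**
Reactants: 6 enol triflate ester
Product: 7 primary alcohol (8β-CH2OH; otherwise as 6)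
Conditions: i-Bu2AlH (3 equiv), CH2Cl2, −78 → 0 °C; Rochelle salt work-up
Reagents that add atoms: none
Why: Hydride reduction removes the only free ester, since C-7 is masked as an orthothioester and C-10 as an enol triflate, both inert to i-Bu2AlH.

**Step 5**
Reactants: 7 neopentyl alcohol
Product: 8 aldehyde (8β-CHO; otherwise as 6)
Conditions: SO3·pyridine, DMSO, i-Pr2NEt, CH2Cl2, 0 °C
Reagents that add atoms: none
Why: Parikh–Doering oxidation gives the non-enolisable neopentyl aldehyde under conditions that spare the sulfides and the triflate.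

**Step 6**
Reactants: 8 aldehyde
Product: 9 methyl enol ether (8β-CH=CHOMe, E/Z mixture; otherwise as 6)
Conditions: Ph3P(CH2OMe)Cl, KN(SiMe3)2, THF, 0 °C; then 8, 0 → 25 °C
Reagents that add atoms: (methoxymethyl)triphenylphosphonium chloride COC[P+](c1ccccc1)(c1ccccc1)c1ccccc1.[Cl-]
Why: Wittig methoxymethylenation adds C-16 at the aldehyde oxidation level.

**Step 7**
Reactants: 9 enol ether
Product: 10 dioxolane (8β-CH2-(1,3-dioxolan-2-yl); otherwise as 6)
Conditions: ethylene glycol, PPTS (cat.), benzene, 50 °C
Reagents that add atoms: ethylene glycol OCCO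
Why: Acid-catalysed addition of the diol to the enol ether and loss of methanol gives a dioxolane that masks C-16 through the palladium, enolate and metathesis steps.

**Step 8**
Reactants: 10 enol triflate
Product: 11 α,β-unsaturated 2-(trimethylsilyl)ethyl ester (C-20 ester on C-5=C-10; 6β-C(SMe)3; 8β-dioxolanylmethyl)
Conditions: Pd(OAc)2 (5 mol %), dppf (10 mol %), Et3N, Me3SiCH2CH2OH, CO (1 atm), DMF, 60 °C
Reagents that add atoms: carbon monoxide [C-]#[O+]; 2-(trimethylsilyl)ethanol C[Si](C)(C)CCO
Why: Palladium-catalysed alkoxycarbonylation of the enol triflate (oxidative addition to zerovalent palladium, CO insertion, alcoholysis) installs C-20 as a fluoride-labile ester and creates the Michael acceptor.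

**Step 9**
Reactants: 11 unsaturated ester; 12 methyl but-3-enoate
Product: 15 diester with quaternary C-10 (10β-allyl; 10α-CO2CH2CH2SiMe3; 5α-[1-(methoxycarbonyl)prop-2-enyl]; 5β-H; 6β-C(SMe)3; C-4 epimers), via lithium dienolate 13 (not isolated), via lithium ester enolate 14 (not isolated)
Conditions: LiN(i-Pr)2, THF, −78 °C, 12; then 11, −78 → −40 °C; then allyl bromide, HMPA, −78 → 0 °C
Reagents that add atoms: allyl bromide C=CCBr
Why: Tandem Michael addition–enolate alkylation: the dienolate should attack C-5 through its α-carbon anti to the bulky 6β-orthothioester (C-4 unit α, 5-H β) and the resulting C-10 enolate should be allylated anti to both α neighbours (C-4 unit and C-11), giving the quaternary C-10 with 10β-allyl and 10α-ester, while C-4 arises as a mixture that is erased in step 12.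

**Step 10**
Reactants: 15 orthothioester
Product: 16 triester (6β-CO2Me; otherwise as 15)
Conditions: HgCl2, HgO, MeOH/H2O (12:1), 25 °C
Reagents that add atoms: methanol CO; water O
Why: Thiophilic divalent mercury assists solvolysis of the orthothioester to the methyl ester, and HgCl2 is too weak an electrophile to oxymercurate the alkenes.

**Step 11**
Reactants: 16 diene triester
Product: 17 tricyclic triester (ring A closed as the C-2=C-3 cyclohexene, trans-fused to ring B; C-4 H/CO2Me epimers)
Conditions: second-generation Grubbs catalyst (H2IMes)(PCy3)Cl2Ru=CHPh (5 mol %), CH2Cl2, 40 °C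
Reagents that add atoms: none
Why: Ring-closing metathesis of the 10β-allyl and C-4 vinyl groups closes ring A as the trans-fused C-2=C-3 cyclohexene with loss of ethylene.

**Step 12**
Reactants: 17 tricyclic triester
Product: 19 4β-methyl-4α-methoxycarbonyl tricyclic triester, via lithium dienolate 18 (not isolated)
Conditions: LiN(i-Pr)2 (1.1 equiv), THF, −78 °C; then MeI, −78 → −20 °C
Reagents that add atoms: iodomethane CI
Why: Deconjugative alkylation: the doubly activated allylic C-4–H is removed in preference to the hindered C-6–H and the ester dienolate should be methylated at C-4 from the β face, anti to the axial 10α-ester, setting the quaternary centre with 4β-methyl and 4α-ester.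

**Step 13**
Reactants: 19 dioxolane
Product: 20 aldehyde (8β-CH2CHO)
Conditions: 1 M HCl, THF, 25 °C
Reagents that add atoms: water O
Why: Aqueous acid hydrolyses the dioxolane to the aldehyde while the esters, the silyl group and the alkenes are stable.

**Step 14**
Reactants: 20 aldehyde
Product: 21 terminal alkyne (8β-propargyl)
Conditions: dimethyl (1-diazo-2-oxopropyl)phosphonate, K2CO3, MeOH, 0 → 25 °C
Reagents that add atoms: dimethyl (1-diazo-2-oxopropyl)phosphonate CC(=O)C(=[N+]=[N-])P(=O)(OC)OC
Why: Seyferth–Gilbert homologation with the Ohira–Bestmann reagent converts the aldehyde to the terminal alkyne, adding C-17 under mildly basic conditions that leave the hindered esters intact.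

**Step 15**
Reactants: 21 alkynyl triester
Product: 23 iodo lactone (20→12α δ-lactone; 13β-iodide; C-2=C-3; 8β-propargyl; 7,19-dimethyl ester), via tetrabutylammonium carboxylate 22 (not isolated)
Conditions: Bu4NF, THF, 0 → 25 °C; then NaHCO3, I2, THF/H2O, 0 °C
Reagents that add atoms: iodine II
Why: Fluoride-induced fragmentation frees only the C-20 carboxylate, which opens the β-iodonium ion of C-12=C-13 at C-12 from the α face (6-exo, trans-diaxial iodolactonisation), closing the δ-lactone and setting 12α-O and 13β-I; the ring A alkene has no free acid to trap its iodonium ion.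

**Step 16**
Reactants: 23 iodo lactone
Product: 24 2β,3β-dihydroxy iodo lactone
Conditions: OsO4 (5 mol %), NMO, acetone/H2O, 25 °C
Reagents that add atoms: osmium tetroxide O=[Os](=O)(=O)=O (catalytic oxygen carrier); N-methylmorpholine N-oxide C[N+]1([O-])CCOCC1; water O
Why: Upjohn dihydroxylation of the only remaining alkene should occur from the β face, anti to the axial 4α-ester and the 10α-lactone carbonyl, giving the cis-2β,3β-diol, while the alkyne and the iodide are inert to OsO4.

**Step 17**
Reactants: 24 dihydroxy iodo lactone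
Product: 25 7,19-dimethyl ester of the target (ring D closed; C-16=C-17 methylene)
Conditions: Bu3SnH (1.3 equiv, syringe pump), AIBN (cat.), benzene (0.01 M), 80 °C
Reagents that add atoms: none
Why: The tributyltin radical abstracts iodine from C-13; the secondary radical, held in the lactone-locked chair of ring C, adds to the internal alkyne carbon C-16 of the axial 8β-propargyl arm, and the vinyl radical at C-17 takes hydrogen from Bu3SnH to give the exocyclic methylene. The closest known reaction type is the tin-hydride-mediated cyclisation of a halide-derived alkyl radical onto a pendant alkyne, as used to build bicyclo[3.2.1]octanes. Ring D (C-8, C-14, C-13, C-16, C-15) closes in the 5-exo-dig mode. The new stereocentre C-13 is fixed by the bridge geometry: the β-face propargyl arm can only reach the β lobe of the radical, so the C-13–C-16 bond is cis to C-15 and trans to the 12α-oxygen whatever the iodide configuration. The step needs cyclisation to outrun hydrogen transfer to the C-13 radical and stannyl addition to the alkyne; slow stannane addition at high dilution and the 1,3-diaxial proximity of radical and alkyne should secure this, and 6-endo attack at C-17 is kinetically disfavoured.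

**Step 18**
Reactants: 25 dimethyl ester
Product: 26 target diacid CNP0212122.1
Conditions: n-PrSLi, HMPA, 25 °C; then 1 M HCl
Reagents that add atoms: none
Why: Thiolate SN2 attack at the methyl carbons cleaves both hindered methyl esters without acyl substitution, so the lactone, the diol, the alkene and all stereocentres should survive.

**Compound list**

1 | methyl 3-oxocyclopent-1-ene-1-carboxylate | COC(=O)C1=CC(=O)CC1 | starting material
2 | buta-1,3-diene | C=CC=C | starting material
3 | methyl (3aR,7aR)-3-oxo-2,3,3a,4,7,7a-hexahydro-1H-indene-7a-carboxylate (cis B/C; C-8 ester, C-10 ketone, C-12=C-13) | COC(=O)[C@]12CC=CC[C@H]1C(=O)CC2 | intermediate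
4 | C-5=C-6 enone of 3 (cis-fused cyclopentenone) | COC(=O)[C@]12CC=CC[C@H]1C(=O)C=C2 | intermediate
5 | lithium C-10 enolate of the 6β-tris(methylthio)methyl adduct | COC(=O)[C@]12CC=CC[C@H]1C(O[Li])=C[C@@H]2C(SC)(SC)SC | intermediate
6 | enol triflate: 10-OTf on C-5=C-10, 6β-C(SMe)3, 8β-CO2Me, 9β-H | COC(=O)[C@]12CC=CC[C@H]1C(OS(=O)(=O)C(F)(F)F)=C[C@@H]2C(SC)(SC)SC | intermediate
7 | alcohol: as 6 with 8β-CH2OH | OC[C@]12CC=CC[C@H]1C(OS(=O)(=O)C(F)(F)F)=C[C@@H]2C(SC)(SC)SC | intermediate
8 | aldehyde: as 6 with 8β-CHO | O=C[C@]12CC=CC[C@H]1C(OS(=O)(=O)C(F)(F)F)=C[C@@H]2C(SC)(SC)SC | intermediate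
9 | methyl enol ether: as 6 with 8β-CH=CHOMe (E/Z mixture) | COC=C[C@]12CC=CC[C@H]1C(OS(=O)(=O)C(F)(F)F)=C[C@@H]2C(SC)(SC)SC | intermediate
10 | dioxolane: as 6 with 8β-(1,3-dioxolan-2-ylmethyl) | O1CCOC1C[C@]23CC=CC[C@H]2C(OS(=O)(=O)C(F)(F)F)=C[C@@H]3C(SC)(SC)SC | intermediate
11 | unsaturated 2-(trimethylsilyl)ethyl ester: C-20 ester on C-5=C-10, 6β-C(SMe)3, 8β-dioxolanylmethyl | O1CCOC1C[C@]23CC=CC[C@H]2C(C(=O)OCC[Si](C)(C)C)=C[C@@H]3C(SC)(SC)SC | intermediate
12 | methyl but-3-enoate | C=CCC(=O)OC | starting material
13 | lithium dienolate of 12 | C=CC=C(O[Li])OC | intermediate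
14 | lithium C-10/C-20 ester enolate of the Michael adduct (5α side chain, 5β-H) | O1CCOC1C[C@]23CC=CC[C@H]2C(=C(O[Li])OCC[Si](C)(C)C)[C@@H](C(C=C)C(=O)OC)[C@@H]3C(SC)(SC)SC | intermediate
15 | diester: 10β-allyl, 10α-CO2CH2CH2SiMe3, 5α-[1-(methoxycarbonyl)prop-2-enyl] (C-4 epimers), 6β-C(SMe)3, 8β-dioxolanylmethyl | O1CCOC1C[C@]23CC=CC[C@H]2[C@@](CC=C)(C(=O)OCC[Si](C)(C)C)[C@@H](C(C=C)C(=O)OC)[C@@H]3C(SC)(SC)SC | intermediate
16 | triester: as 15 with 6β-CO2Me | O1CCOC1C[C@]23CC=CC[C@H]2[C@@](CC=C)(C(=O)OCC[Si](C)(C)C)[C@@H](C(C=C)C(=O)OC)[C@@H]3C(=O)OC | intermediate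
17 | tricyclic triester: ring A as C-2=C-3 cyclohexene trans-fused to ring B, C-4 H/CO2Me (epimers) | O1CCOC1C[C@]23CC=CC[C@H]2[C@@]2(CC=CC(C(=O)OC)[C@H]2[C@@H]3C(=O)OC)C(=O)OCC[Si](C)(C)C | intermediate
18 | lithium C-4/C-19 dienolate of 17 | O1CCOC1C[C@]23CC=CC[C@H]2[C@@]2(CC=CC(=C(O[Li])OC)[C@H]2[C@@H]3C(=O)OC)C(=O)OCC[Si](C)(C)C | intermediate
19 | tricyclic triester with 4β-methyl and 4α-CO2Me | O1CCOC1C[C@]23CC=CC[C@H]2[C@@]2(CC=C[C@@](C)(C(=O)OC)[C@H]2[C@@H]3C(=O)OC)C(=O)OCC[Si](C)(C)C | intermediate
20 | aldehyde: as 19 with 8β-CH2CHO | O=CC[C@]23CC=CC[C@H]2[C@@]2(CC=C[C@@](C)(C(=O)OC)[C@H]2[C@@H]3C(=O)OC)C(=O)OCC[Si](C)(C)C | intermediate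
21 | alkyne: as 19 with 8β-propargyl | C#CC[C@]23CC=CC[C@H]2[C@@]2(CC=C[C@@](C)(C(=O)OC)[C@H]2[C@@H]3C(=O)OC)C(=O)OCC[Si](C)(C)C | intermediate
22 | tetrabutylammonium C-20 carboxylate of 21 | C#CC[C@]23CC=CC[C@H]2[C@@]2(CC=C[C@@](C)(C(=O)OC)[C@H]2[C@@H]3C(=O)OC)C(=O)[O-].CCCC[N+](CCCC)(CCCC)CCCC | intermediate
23 | iodo lactone: 20→12α δ-lactone, 13β-iodide, C-2=C-3, 8β-propargyl, 7,19-dimethyl ester | C#CC[C@]23C[C@H](I)[C@@H]1C[C@H]2[C@@]2(CC=C[C@@](C)(C(=O)OC)[C@H]2[C@@H]3C(=O)OC)C(=O)O1 | intermediate
24 | 2β,3β-dihydroxy iodo lactone | C#CC[C@]23C[C@H](I)[C@@H]1C[C@H]2[C@@]2(C[C@H](O)[C@H](O)[C@@](C)(C(=O)OC)[C@H]2[C@@H]3C(=O)OC)C(=O)O1 | intermediate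
25 | 7,19-dimethyl ester of the target (ring D closed) | C=C1C[C@]23C[C@H]1[C@@H]1C[C@H]2[C@@]2(C[C@H](O)[C@H](O)[C@@](C)(C(=O)OC)[C@H]2[C@@H]3C(=O)OC)C(=O)O1 | intermediate
26 | CNP0212122.1 (2β,3β-dihydroxy-gibberell-16-ene-7,19,20-trioic acid 20→12α-lactone) | C=C1C[C@]23C[C@H]1[C@@H]1C[C@H]2[C@@]2(C[C@H](O)[C@H](O)[C@@](C)(C(=O)O)[C@H]2[C@@H]3C(=O)O)C(=O)O1 | target

**Totals.** Total step count: 18. Longest linear sequence: 18 steps (1 → 26); 12 enters at step 9.

**Steps most likely to fail**

Step 9 (tandem Michael addition–allylation). The congested lithium enolate 14 may be protonated or O-allylated instead of C-allylated, or the allyl group may enter cis to the C-4 unit. The fallback makes the quaternary centre by a sigmatropic shift instead of an intermolecular alkylation. It sets out from triflate 10: carbonylation with allyl alcohol in place of the silyl alcohol (Pd(OAc)2, dppf, Et3N, CO, DMF) should give allyl enoate F1. Addition of dienolate 13 at −78 °C gives lithium allyl ester enolate F2, which is silylated with Me3SiCl to ketene silyl acetal F3. On warming, an Ireland–Claisen rearrangement should deliver the allyl group intramolecularly to the β face of C-10, giving silyl ester F4 and, after aqueous work-up, acid F5. Mitsunobu esterification with 2-(trimethylsilyl)ethanol (PPh3, DIAD) comes back to the route at 15.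

Step 1 (enantioselective cycloaddition). The β-ester may reduce catalyst turnover or facial discrimination, so that the adduct is formed with insufficient enantiomeric enrichment. The fallback replaces asymmetric catalysis by resolution. It sets out from 1 and 2, which are combined under Et2AlCl promotion (CH2Cl2, −20 °C) to give 3 together with its enantiomer F6. The two are separated by preparative supercritical-fluid chromatography on a cellulose-carbamate chiral phase, and the route is rejoined at 3.

Step 17 (radical ring closure). Hydrogen transfer to the C-13 radical before cyclisation, or stannyl radical addition to the alkyne, may give the reduced, uncyclised lactone. The fallback closes ring D by a polar pathway. It sets out from 24: Zn in AcOH/THF eliminates iodide and carboxylate reductively to regenerate the C-12=C-13 alkene in enyne acid F7. Monovalent-gold catalysis with [(t-Bu2(2-biphenylyl)P)Au(NCMe)]SbF6 (CH2Cl2, 25 °C) should then effect 5-exo-dig attack of the alkene on the activated alkyne with anti capture at C-12 by the C-20 acid, followed by protodeauration. This comes back to the route at 25.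

**Further compounds**

F1 | step 9 | allyl enoate (allyl C-20 ester on C-5=C-10, 6β-C(SMe)3, 8β-dioxolanylmethyl) | O1CCOC1C[C@]23CC=CC[C@H]2C(C(=O)OCC=C)=C[C@@H]3C(SC)(SC)SC
F2 | step 9 | lithium allyl ester enolate of the Michael adduct | O1CCOC1C[C@]23CC=CC[C@H]2C(=C(O[Li])OCC=C)[C@@H](C(C=C)C(=O)OC)[C@@H]3C(SC)(SC)SC
F3 | step 9 | allyl trimethylsilyl ketene acetal | O1CCOC1C[C@]23CC=CC[C@H]2C(=C(O[Si](C)(C)C)OCC=C)[C@@H](C(C=C)C(=O)OC)[C@@H]3C(SC)(SC)SC
F4 | step 9 | trimethylsilyl ester with 10β-allyl quaternary centre | O1CCOC1C[C@]23CC=CC[C@H]2[C@@](CC=C)(C(=O)O[Si](C)(C)C)[C@@H](C(C=C)C(=O)OC)[C@@H]3C(SC)(SC)SC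
F5 | step 9 | C-20 acid with 10β-allyl quaternary centre | O1CCOC1C[C@]23CC=CC[C@H]2[C@@](CC=C)(C(=O)O)[C@@H](C(C=C)C(=O)OC)[C@@H]3C(SC)(SC)SC
F6 | step 1 | enantiomer of 3, methyl (3aS,7aS)-3-oxo-2,3,3a,4,7,7a-hexahydro-1H-indene-7a-carboxylate | COC(=O)[C@@]12CC=CC[C@@H]1C(=O)CC2
F7 | step 17 | enyne acid (C-20 acid, C-12=C-13, 8β-propargyl, 2β,3β-diol, 7,19-dimethyl ester) | C#CC[C@]23CC=CC[C@H]2[C@@]2(C[C@H](O)[C@H](O)[C@@](C)(C(=O)OC)[C@H]2[C@@H]3C(=O)OC)C(=O)O
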